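Ring B is a 2,4-dioxygenated 6-pentylbenzoate, the pattern of a folded 3,5,7-trioxododecanoate, and its carboxyl carbon is esterified to O4 of ring A. The route therefore cuts two bonds of ring B at once: the depside C(=O)–O bond and the ring C1–C6 bond. Heating a 6-(2,4-dioxononyl)dioxinone, an acetone-masked triketo acid, with benzyl olivetolate releases an acylketene that the free ring A 4-OH captures; amine base then folds the tethered chain by aldol condensation into ring B. Ring A is supplied by benzyl esterification of olivetolic acid. Methylation of ring B O4, chlorination at ring B C3 and debenzylation complete the target.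

Key step: step 5

Remark: olivetolic acid (2,4-dihydroxy-6-pentylbenzoic acid) is taken as a purchasable starting material. The di- and triketo compounds are drawn as keto tautomers although they will be largely enolised. The cyclic aldol intermediate of step 5 is a transient mixture of diastereomers whose configuration is lost on aromatisation. Its aromatisation requires loss of one molecule of water only; the two remaining ring carbonyls become the phenolic hydroxyls by tautomerisation.

Step 1
Reactants: 1 2,2,6-trimethyl-4H-1,3-dioxin-4-one; 2 acetyl chloride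
Product: 3 2,2-dimethyl-6-(2-oxopropyl)-4H-1,3-dioxin-4-one
Conditions: 1 (2 equiv), LiN(SiMe3)2 (2 equiv), THF, −78 °C; then 2 (1 equiv), −78 °C; 1 M HCl
Reagents that add atoms: none
Why: γ-Deprotonation of the 6-methyl group gives the lithium dienolate, which undergoes Claisen-type C-acylation at its exocyclic carbon, the twofold excess of enolate absorbing the proton of the more acidic product.

Step 2
Reactants: 4 hexanoyl chloride
Product: 5 N-methoxy-N-methylhexanamide
Conditions: MeNH(OMe)·HCl, K2CO3, H2O/CH2Cl2, 0 °C to rt
Reagents that add atoms: N,O-dimethylhydroxylamine hydrochloride, CNOC.Cl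
Why: Schotten–Baumann N-acylation of the hydroxylamine by the acid chloride under biphasic carbonate should give the N-methoxy-N-methylamide cleanly.

Step 3
Reactants: 3 2,2-dimethyl-6-(2-oxopropyl)-4H-1,3-dioxin-4-one; 5 N-methoxy-N-methylhexanamide
Product: 6 2,2-dimethyl-6-(2,4-dioxononyl)-4H-1,3-dioxin-4-one
Conditions: LiN(i-Pr)2 (2.2 equiv), THF, −78 °C; then 5, −78 to −40 °C; 1 M HCl
Reagents that add atoms: none
Why: Double deprotonation gives the dicarbonyl dianion whose terminal carbanion adds to the N-methoxy-N-methylamide (dianion Claisen acylation), and the chelated tetrahedral adduct collapses only on quench, which prevents over-acylation.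

Step 4
Reactants: 7 olivetolic acid (2,4-dihydroxy-6-pentylbenzoic acid); 8 benzyl bromide
Product: 9 benzyl olivetolate (benzyl 2,4-dihydroxy-6-pentylbenzoate)
Conditions: 8 (1.05 equiv), KHCO3 (1.2 equiv), DMF, rt
Reagents that add atoms: none
Why: Hydrogencarbonate ionises only the carboxylic acid, and SN2 O-alkylation of the carboxylate by benzyl bromide gives the benzyl ester without touching the phenols and without acyl substitution at the hindered carbonyl, while room temperature avoids decarboxylation of the β-resorcylic acid.

Step 5
Reactants: 6 2,2-dimethyl-6-(2,4-dioxononyl)-4H-1,3-dioxin-4-one; 9 benzyl olivetolate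
Product: 13 benzyl 4-[(2,4-dihydroxy-6-pentylbenzoyl)oxy]-2-hydroxy-6-pentylbenzoate, via acylketene 10 (not isolated), via aryl triketo ester 11 (not isolated), via cyclic aldol 12 (not isolated)
Conditions: 9 (2 equiv), PhMe, 110 °C, slow addition of 6; then Et3N, CH2Cl2, 0 °C; then TFA, 0 °C to rt
Reagents that add atoms: none
Why: Thermal retro-[4+2] cleavage of the dioxinone expels acetone and leaves acylketene 10, across which the phenolic O4–H of 9 adds through a six-membered hydrogen-transfer transition state to give aryl triketo ester 11, so the hindered 2,6-disubstituted benzoate ester is formed without any acyl-substitution step. Et3N then enolises C2 of 11, which attacks the C7 ketone in a 6-(enolendo)-exo-trig aldol closure that forms the C1–C6 bond of ring B; acid-promoted loss of one molecule of water from 12 and tautomerisation of the two remaining ring ketones give the aromatic ring with OH at C2 and C4 and pentyl at C6. The closest known reaction types are the acetoacetylation of phenols by dioxinone thermolysis and the aldol aromatisation of 3,5,7-triketo esters to 6-alkyl-2,4-dihydroxybenzoates. No stereocentre survives, since the two sp3 centres of 12 are erased on aromatisation. Site selectivity for O4 over O2 of 9 follows from the 2-OH being hydrogen-bonded to, and crowded by, the benzyl ester, and an excess of 9 together with slow addition of 6 keeps bimolecular capture ahead of self-trapping of the ketene by its own enol oxygen. C-aldol closure is favoured over O-cyclisation to a pyranone with loss of aryloxide by using a weak amine base at 0 °C in an aprotic solvent.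

Step 6
Reactants: 13 benzyl 4-[(2,4-dihydroxy-6-pentylbenzoyl)oxy]-2-hydroxy-6-pentylbenzoate
Product: 14 benzyl 2-hydroxy-4-[(2-hydroxy-4-methoxy-6-pentylbenzoyl)oxy]-6-pentylbenzoate
Conditions: MeI (1.05 equiv), K2CO3, acetone, rt
Reagents that add atoms: iodomethane, CI
Why: Williamson O-methylation with one equivalent of MeI should take the ring B 4-OH, the only phenol not locked in a hydrogen bond to an ortho carbonyl and the most acidic one, as is usual for 2,4-dihydroxybenzoates.

Step 7
Reactants: 14 benzyl 2-hydroxy-4-[(2-hydroxy-4-methoxy-6-pentylbenzoyl)oxy]-6-pentylbenzoate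
Product: 15 benzyl 4-[(3-chloro-2-hydroxy-4-methoxy-6-pentylbenzoyl)oxy]-2-hydroxy-6-pentylbenzoate
Conditions: SO2Cl2 (1.0 equiv, slow addition), i-Bu2NH (10 mol%), PhMe, 0 °C to rt
Reagents that add atoms: sulfuryl chloride, O=S(=O)(Cl)Cl
Why: Secondary-amine-catalysed ortho-chlorination of phenols by SO2Cl2 in a non-polar solvent (electrophilic aromatic substitution through an amine-bound chlorinating species, taken to be the N-chloroamine, that is hydrogen-bonded to the phenolic oxygen) places chlorine next to a hydroxyl group, and ring B, which carries both OH and OMe donors, is markedly more electron-rich than the acyloxy-substituted ring A and has C3 as its only position ortho to OH.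

Step 8
Reactants: 15 benzyl 4-[(3-chloro-2-hydroxy-4-methoxy-6-pentylbenzoyl)oxy]-2-hydroxy-6-pentylbenzoate
Product: 16 4-[(3-chloro-2-hydroxy-4-methoxy-6-pentylbenzoyl)oxy]-2-hydroxy-6-pentylbenzoic acid
Conditions: H2 (1 atm), 10% Pd/C, EtOAc, rt, stopped after 1 equiv of H2
Reagents that add atoms: none
Why: Catalytic hydrogenolysis of the benzyl ester under neutral, base-free conditions is much faster than reduction of an aryl C–Cl bond, so the chlorine and the hindered depside ester should be left intact when the reaction is stopped at one equivalent of hydrogen.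

Compound list
1 | 2,2,6-trimethyl-4H-1,3-dioxin-4-one | CC1=CC(=O)OC(C)(C)O1 | starting material
2 | acetyl chloride | CC(=O)Cl | starting material
3 | 2,2-dimethyl-6-(2-oxopropyl)-4H-1,3-dioxin-4-one | CC(=O)CC1=CC(=O)OC(C)(C)O1 | intermediate
4 | hexanoyl chloride | CCCCCC(=O)Cl | starting material
5 | N-methoxy-N-methylhexanamide | CCCCCC(=O)N(C)OC | intermediate
6 | 2,2-dimethyl-6-(2,4-dioxononyl)-4H-1,3-dioxin-4-one | CCCCCC(=O)CC(=O)CC1=CC(=O)OC(C)(C)O1 | intermediate
7 | olivetolic acid (2,4-dihydroxy-6-pentylbenzoic acid) | CCCCCc1cc(O)cc(O)c1C(=O)O | starting material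
8 | benzyl bromide | BrCc1ccccc1 | starting material
9 | benzyl 2,4-dihydroxy-6-pentylbenzoate (benzyl olivetolate) | CCCCCc1cc(O)cc(O)c1C(=O)OCc1ccccc1 | intermediate
10 | 3,5,7-trioxododec-1-en-1-one (acylketene) | CCCCCC(=O)CC(=O)CC(=O)C=C=O | intermediate (not isolated)
11 | benzyl 2-hydroxy-6-pentyl-4-[(3,5,7-trioxododecanoyl)oxy]benzoate | CCCCCC(=O)CC(=O)CC(=O)CC(=O)Oc1cc(O)c(C(=O)OCc2ccccc2)c(CCCCC)c1 | intermediate (not isolated)
12 | benzyl 2-hydroxy-4-[(2-hydroxy-4,6-dioxo-2-pentylcyclohexane-1-carbonyl)oxy]-6-pentylbenzoate (mixture of diastereomers) | CCCCCC1(O)CC(=O)CC(=O)C1C(=O)Oc1cc(O)c(C(=O)OCc2ccccc2)c(CCCCC)c1 | intermediate (not isolated)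
13 | benzyl 4-[(2,4-dihydroxy-6-pentylbenzoyl)oxy]-2-hydroxy-6-pentylbenzoate | CCCCCc1cc(OC(=O)c2c(CCCCC)cc(O)cc2O)cc(O)c1C(=O)OCc1ccccc1 | intermediate
14 | benzyl 2-hydroxy-4-[(2-hydroxy-4-methoxy-6-pentylbenzoyl)oxy]-6-pentylbenzoate | CCCCCc1cc(OC(=O)c2c(CCCCC)cc(OC)cc2O)cc(O)c1C(=O)OCc1ccccc1 | intermediate
15 | benzyl 4-[(3-chloro-2-hydroxy-4-methoxy-6-pentylbenzoyl)oxy]-2-hydroxy-6-pentylbenzoate | CCCCCc1cc(OC(=O)c2c(CCCCC)cc(OC)c(Cl)c2O)cc(O)c1C(=O)OCc1ccccc1 | intermediate
16 | 4-[(3-chloro-2-hydroxy-4-methoxy-6-pentylbenzoyl)oxy]-2-hydroxy-6-pentylbenzoic acid | CCCCCc1cc(OC(=O)c2c(CCCCC)cc(OC)c(Cl)c2O)cc(O)c1C(=O)O | target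

Total step count: 8.
Longest linear sequence: 6 steps (steps 1, 3, 5, 6, 7 and 8, from dioxinone 1); steps 2 and 4 are one-step side branches.

Steps most likely to fail

1. Step 5. Capture of the ketene by the phenol may be outrun by self-trapping of the ketene through its own enol oxygen. Acylation may also occur at the hydrogen-bonded O2. The aryl triketo ester may cyclise through oxygen with expulsion of the aryloxide instead of through carbon. Fallback: the depside bond would be made by conventional acylation with a preformed ring B acid. Setting out from 9, O-methylation of the unchelated 4-OH (MeI, K2CO3, acetone) would give benzyl 2-hydroxy-4-methoxy-6-pentylbenzoate F1. Hydrogenolysis (H2, 10% Pd/C, EtOAc) would then give 2-hydroxy-4-methoxy-6-pentylbenzoic acid F2. Treatment with (CF3CO)2O in toluene at rt would convert this acid into 2-hydroxy-4-methoxy-6-pentylbenzoic trifluoroacetic anhydride F3, which would acylate the free 4-OH of a second portion of 9. The path comes back to the route at 14, bypassing 13.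

2. Step 7. The hydrogen bond from the ring B 2-OH to the depside carbonyl may blunt the directing effect, so that chlorine enters para to that hydroxyl (C5), attacks ring A, or enters twice. Fallback: C5 would be blocked with bromine first. Setting out from 14, NBS (1 equiv, MeCN, 0 °C) should brominate ring B para to its hydroxyl, next to the pentyl group, to give benzyl 4-[(3-bromo-6-hydroxy-4-methoxy-2-pentylbenzoyl)oxy]-2-hydroxy-6-pentylbenzoate F4. SO2Cl2 in CH2Cl2 at 0 °C would then chlorinate the only open position of ring B to give benzyl 4-[(3-bromo-5-chloro-6-hydroxy-4-methoxy-2-pentylbenzoyl)oxy]-2-hydroxy-6-pentylbenzoate F5. Hydrogenolysis (H2, 10% Pd/C, NaOAc, EtOAc) cleaves aryl C–Br bonds far faster than aryl C–Cl bonds; it would remove bromine and the benzyl group together and come back to the route at 16.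

3. Step 8. Hydrogenolytic loss of the aryl chlorine may accompany or follow debenzylation. Fallback: the benzyl group would be removed without hydrogen. Setting out from 15, BCl3 with pentamethylbenzene as benzyl-cation scavenger (CH2Cl2, −78 °C) would cleave the benzyl ester, which is activated by chelation of boron between the ring A 2-oxygen and the ester carbonyl. Aqueous work-up would give 16 directly. The ring B methoxy group is not ortho to a carbonyl and should survive at this temperature. This path makes no new compound (entry F0 below).

Further compounds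
F1 | step 5 | benzyl 2-hydroxy-4-methoxy-6-pentylbenzoate | CCCCCc1cc(OC)cc(O)c1C(=O)OCc1ccccc1
F2 | step 5 | 2-hydroxy-4-methoxy-6-pentylbenzoic acid | CCCCCc1cc(OC)cc(O)c1C(=O)O
F3 | step 5 | 2-hydroxy-4-methoxy-6-pentylbenzoic trifluoroacetic anhydride | CCCCCc1cc(OC)cc(O)c1C(=O)OC(=O)C(F)(F)F
F4 | step 7 | benzyl 4-[(3-bromo-6-hydroxy-4-methoxy-2-pentylbenzoyl)oxy]-2-hydroxy-6-pentylbenzoate | CCCCCc1cc(OC(=O)c2c(CCCCC)c(Br)c(OC)cc2O)cc(O)c1C(=O)OCc1ccccc1
F5 | step 7 | benzyl 4-[(3-bromo-5-chloro-6-hydroxy-4-methoxy-2-pentylbenzoyl)oxy]-2-hydroxy-6-pentylbenzoate | CCCCCc1cc(OC(=O)c2c(CCCCC)c(Br)c(OC)c(Cl)c2O)cc(O)c1C(=O)OCc1ccccc1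
F0 | step 8 | none | none
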